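- Divide the rate at which Q is spent by the rate at which Z is spent, and time drops out of the reckoning. I set out from these flasks and readings.

common to all: Z 0.014 M; L 0.28 mM

| run | Q | temperature | remark | time |
|---|---|---|---|---|
| summer | 0.0056 M | 4 °C | run made earlier |  |
| dawn | 0.0084 M | 12 °C | run made earlier |  |
| south-east | 0.0112 M | 0 °C |  | 2.5 min |
| north | 0.0112 M | 15 °C |  | 2.5 min |
| south | 0.0112 M |  | at 15 °C until 30 s, from then on at 0 °C | 2.5 min |

summer run (percent of the Z charged)

| time / min | X / % |
|---|---|
| 0.167 | 14 |
| 0.500 | 38 |
| 0.833 | 43 |
| 1.33 | 43 |
| 2.00 | 39 |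
| 2.50 | 40 |
| 3.00 | 44 |

dawn run (percent of the Z charged)

| time / s | X / % |
|---|---|
| 10.0 | 39 |
| 12.0 | 46 |
| 15.0 | 51 |
| 30.0 | 60 |
| 40.0 | 63 |
| 60.0 | 59 |
| 90.0 | 60 |

(readings scatter by 2 percentage points)



1. the flask with the highest amount of X, in percent of the Z charged ("all alike" if they lie within 1.5 percentage points) (south-east / north / south / all alike)
2. final X, as a percentage of the Z charged, in south-east
3. final X, as a percentage of the Z charged, in north
4. final X, as a percentage of the Z charged, in south

- The plateaus read as one Q spent per Z: summer hovered between 39% and 44% on a Q charge of 40.0% of the Z charge, and dawn read 60% on 60.0%.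
- So my bench rule, with Q charged below Z, was that X stops at what the Q charge allows, Q being the limiting reagent. In south-east, north and south, Q over Z came to 80.0%, and I called this the ceiling: the share of the Z charged that the Q charge can turn into X.
- The rule stops where the Q charge passes the Z charge, and here it stood below that border.
- It also needs time. Summer's pace, 38% at 0.500 min, carried on to the ceiling, reckoned out at 1.05 min, which is less than the 2.5 min allowed, though this is only an estimate, since south-east runs colder than summer.
- Dawn's bend came at its own ceiling, with 60% at 30.0 s and 60% at 90.0 s, so I read it as arrival, not as a stall, and I expected the ceiling in south-east, north and south.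
- The forecast differed: south-east highest, with south-east 77%, north 52% and south 54%, holding of 15 °C that “the catalyst dies in seconds”.
- The simulation gave all alike: south-east 80.0%, north 80.0%, south 80.0%, each at the ceiling 80.0%.

    Z + Q + G → X + G, rate k1*[Z]*[Q]*[G]/(1 + ([Z]/sat1)) (26.0 mM, k = 1.00 × 10⁵ M⁻² s⁻¹, Ea = 18.0 kJ mol⁻¹)
    L → G (k = 0.0240 s⁻¹, Ea = 74.0 kJ mol⁻¹)
    (constants at 0 °C)

- In the neighbour flask, like south but with 0.019 M of Q, the same ratio came to 1.36, past the border. There Z was the charge that ran out first: X reached 100% of the Z charged with Z at 0%, and the excess over the Z charge reckons to 26.3% of the Q charge, where the flask held 26%.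

The runs come from a simulation for substances that don't exist, and the scatter is random.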